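Time read by itself misleads: east stops at 0.80 h, sooner than north-west at 1.5 h, but it holds 15 µM of free enzyme against 3.5 µM.

| setting | dusk | autumn | north-west | east |
|---|---|---|---|---|
| starting material | 52 mM | 35 mM | 35 mM | 35 mM |
| second substrate | 175 mM | 88 mM | 175 mM | 175 mM |
| free enzyme | 3.5 µM | 3.5 µM | 3.5 µM | 15 µM |
| temperature | 37 °C | 37 °C | 37 °C | 37 °C |
| remark | run made earlier | run made earlier |  |  |
| time |  |  | 1.5 h | 0.80 h |

- dusk (time / min: target / %, starting material / %): 10.0: 15.3, 83.5; 20.0: 29.3, 69.6; 25.0: 35.4, 62.8; 40.0: 51.6, 48.3; 50.0: 59.8, 40.3
- autumn (time / min: target / %, starting material / %): 10.0: 17.4, 82.7; 20.0: 32.1, 68.0; 25.0: 37.8, 61.9; 40.0: 53.6, 46.4; 50.0: 60.9, 37.6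

(each reading ± 0.5 percentage points)

- no earlier run changes the charge of free enzyme; that part of a forecast is a guess

1. which one finishes higher in amount of target, in percent of the starting material charged ("neither" within 2 percentage points) (north-west / east / neither)
2. amount of target at the end, in percent of the starting material charged, north-west
3. amount of target at the end, in percent of the starting material charged, east

1. Pseudo-first-order extreme: the rate follows the starting material left. Autumn's last reading gives the constant k = 0.0196 min⁻¹, with the scatter of that reading. East's enzyme dose is 4.02: N, defined as k times time times enzyme charge over autumn's charge. The share left is then e^(−N). The scaling with enzyme is a guess, since no earlier run changes that charge.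

2. North-west has N = 1.76, so target 82.8%. East has N = 4.02, so target 98.2%.

3. Zero-order extreme: the enzyme keeps its opening speed. Autumn's first reading, 17.4% in 10.0 min, clears the charge in 57.5 min, sooner than north-west stops. This extreme therefore gives 100% there.

4. Dividing dusk's first rate in mM by autumn's removes time. The ratio is 1.31. The first extreme gives the charge ratio, 1.49, and the second gives 1. Second substrate differs too, so this is rough, but the reading stands nearer the first extreme. This reckoning places each flask a little above step 2.

The forecast gives east as higher, with 83% for north-west and 96% for east, on the ground “Assuming rate scales with enzyme”. Its east figure lies below the value in step 2.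

The flask gives 87.0% in north-west and 99.5% in east, so east finishes higher.

    free enzyme → unfolded enzyme (k = 0.00310 min⁻¹, Ea = 267 kJ mol⁻¹)
    starting material + free enzyme ⇌ first complex (K = 15.0 M⁻¹, k = 40000 M⁻¹ s⁻¹, Ea = 14.0 kJ mol⁻¹, ΔH = −53.0 kJ mol⁻¹)
    first complex ⇌ loaded enzyme + first product (K = 0.0330 M, k = 770 min⁻¹, Ea = 62.0 kJ mol⁻¹, ΔH = −28.0 kJ mol⁻¹)
    second substrate + loaded enzyme ⇌ second complex (K = 9.60 M⁻¹, k = 1.60 × 10⁵ M⁻¹ min⁻¹, Ea = 43.0 kJ mol⁻¹, ΔH = −8.00 kJ mol⁻¹)
    second complex → free enzyme + target (k = 1800 min⁻¹, Ea = 59.0 kJ mol⁻¹)
    (constants at 37 °C)

The largest single effect is the difference in enzyme charge: with that difference taken away, east gives 65.9%, where N, cut to 0.939, says 60.9%. East also ends with 12.2% of its catalyst as unfolded enzyme, which N does not hold. With that share taken off over the whole run, N is 3.53, which says 97.1% target, above north-west's result.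

A neighbour flask, east with 44 mM of second substrate, keeps N = 4.02, which says 98.2%. It gives 88.5%, with 30% of its second substrate left.

(The data stem from a simulated flask with made-up constants; scatter was added.)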